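**Retrosynthetic overview**

- Ring C of the flavanone is treated as a hetero-Diels–Alder adduct. O1–C8a–C4a–C4 (rings A and C, with C4 at the aldehyde oxidation level and carried as a 4-methoxy group) is an ortho-quinone methide heterodiene, and C2–C3 with phenyl ring B is styrene. Cutting O1–C2 and C3–C4 leads back to a ring A salicylaldehyde, HC(OMe)3 and styrene.
- The salicylaldehyde comes from ortho-formylation of a mirror-symmetric phenol whose OH (the future O1) is para to the benzylic CH2. Either ortho position gives the same aldehyde, and the benzyl group ends on C6, not C8.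
- The C6–CH2–aryl link is made by lithiation between the two benzyloxy groups of O-silylated 3,5-bis(benzyloxy)phenol, addition to 2,3-bis(benzyloxy)benzaldehyde and ionic reduction of the carbinol.
- Ring order: ring A, ring B and the catechol ring are bought. Ring C is the only ring formed (step 6, which sets C2). C4–OMe is then taken to C4–OH and C4=O, and four benzyl ethers are removed by hydrogenolysis.

Key step: step 6

Assumption: 3,5-bis(benzyloxy)phenol is taken as a purchasable starting material, and the C4 configurations of 14 and 15 are drawn as expected but do not matter, because C4 becomes the ketone in step 8.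

**Route**

Step 1
Reactants: 1 3,5-bis(benzyloxy)phenol
Product: 2 [3,5-bis(benzyloxy)phenoxy]triisopropylsilane
Conditions: TIPSCl, imidazole, DMF, rt
Reagents that add atoms: triisopropylsilyl chloride, CC(C)[Si](Cl)(C(C)C)C(C)C
Why: Silylation of a phenol; the bulky, weakly coordinating silyloxy group masks the future O1 and should not compete as an ortho-director in step 2.

Step 2
Reactants: 2 [3,5-bis(benzyloxy)phenoxy]triisopropylsilane; 3 2,3-bis(benzyloxy)benzaldehyde
Product: 5 [2,6-bis(benzyloxy)-4-(triisopropylsilyloxy)phenyl][2,3-bis(benzyloxy)phenyl]methanol (racemic), via 4-lithio aryl silyl ether 4 (not isolated)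
Conditions: n-BuLi, THF, 0 °C; then 3, −78 °C → 0 °C; NH4Cl (aq)
Reagents that add atoms: none
Why: Directed ortho-metalation at the one position flanked by two coordinating benzyloxy groups (the positions next to the hindered silyloxy group are less acidic and shielded), then 1,2-addition of the aryllithium to the aldehyde; the carbinol centre forms racemic and is removed in step 3.

Step 3
Reactants: 5 [2,6-bis(benzyloxy)-4-(triisopropylsilyloxy)phenyl][2,3-bis(benzyloxy)phenyl]methanol
Product: 6 {3,5-bis(benzyloxy)-4-[2,3-bis(benzyloxy)benzyl]phenoxy}triisopropylsilane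
Conditions: Et3SiH, CF3CO2H, CH2Cl2, 0 °C
Reagents that add atoms: none
Why: Ionic hydrogenation; the diarylcarbinol ionises readily to a cation stabilised by two ortho-alkoxy groups and the para-silyloxy group, and the silane delivers hydride, while benzyl and aryl silyl ethers should survive brief exposure to the acid at 0 °C.

Step 4
Reactants: 6 {3,5-bis(benzyloxy)-4-[2,3-bis(benzyloxy)benzyl]phenoxy}triisopropylsilane
Product: 7 3,5-bis(benzyloxy)-4-[2,3-bis(benzyloxy)benzyl]phenol
Conditions: Bu4NF, THF, 0 °C; NH4Cl (aq)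
Reagents that add atoms: none
Why: Fluoride cleavage of an aryl silyl ether, which leaves the benzyl ethers and the diarylmethane untouched.

Step 5
Reactants: 7 3,5-bis(benzyloxy)-4-[2,3-bis(benzyloxy)benzyl]phenol
Product: 9 4,6-bis(benzyloxy)-5-[2,3-bis(benzyloxy)benzyl]-2-hydroxybenzaldehyde, via 2-(hydroxymethyl)phenol magnesium salt 8 (not isolated)
Conditions: MgCl2, Et3N, (CH2O)n, MeCN, reflux; 1 M HCl work-up
Reagents that add atoms: paraformaldehyde (reacts as formaldehyde), C=O
Why: Magnesium-mediated ortho-formylation (Casnati–Skattebøl): the magnesium phenoxide delivers formaldehyde to the ortho carbon and a second formaldehyde oxidises the salicyl alcohol by hydride transfer; the two ortho positions are equivalent by symmetry and the para position is blocked, so only one aldehyde can form.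

Step 6
Reactants: 9 4,6-bis(benzyloxy)-5-[2,3-bis(benzyloxy)benzyl]-2-hydroxybenzaldehyde; 10 styrene; 11 trimethyl orthoformate
Product: 14 (2S,4S)-5,7-bis(benzyloxy)-6-[2,3-bis(benzyloxy)benzyl]-4-methoxyflavan (2,4-cis), via salicylaldehyde dimethyl acetal 12 (not isolated), via 4-methoxy ortho-quinone methide 13 (not isolated)
Conditions: IDPi (imidodiphosphorimidate from two 3,3'-diaryl-BINOL units, N-triflyl; 5 mol%; the enantiomer found in a two-run screen to give the 2S adduct), 10 (5 equiv), 11 (1.2 equiv), CHCl3, −20 °C → rt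
Reagents that add atoms: trimethyl orthoformate (compound 11), COC(OC)OC
Why: Proposed new method: the acid and HC(OMe)3 turn aldehyde 9 into acetal 12, which loses methanol to the 4-methoxy ortho-quinone methide 13, present as its O1-protonated oxocarbenium form that is ion-paired and O1–H hydrogen-bonded to the chiral imidodiphosphorimidate anion; the CH2 terminus of styrene attacks C4 and the developing C2 benzylic cation is captured by O1 in an asynchronous inverse-demand hetero-[4+2] step. The closest known reaction types are the achiral acid-promoted three-component reaction of salicylaldehydes, orthoformates and styrenes to 4-alkoxy-2-arylchromans and the chiral Brønsted acid-catalysed [4+2] cycloaddition of 4-aryl ortho-quinone methides with styrenes; the 4-alkoxy heterodiene has not been shown in enantioselective form. Ring C closes as a six-membered ring by C3–C4 bond formation followed at once by O1–C2 closure onto the benzylic cation (formal [4+2], both bonds in one step). C2 (S) is set by the face of styrene that the confined anion leaves open (catalyst control), and C4 follows from the endo placement of phenyl, which should give the 2,4-cis adduct. The step needs regioselectivity, which the polarity match between cationic C4 and the phenyl-stabilised C2 secures, and chemoselectivity over acid-induced oligomerisation of styrene, which is favoured by the easy formation of the 2,4,6-trioxygenated cation and by O1 being the only free phenol.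

Step 7
Reactants: 14 (2S,4S)-5,7-bis(benzyloxy)-6-[2,3-bis(benzyloxy)benzyl]-4-methoxyflavan
Product: 15 (2S,4R)-5,7-bis(benzyloxy)-6-[2,3-bis(benzyloxy)benzyl]flavan-4-ol (2,4-trans drawn; any C4 epimer is carried along)
Conditions: TsOH·H2O (10 mol%), THF/H2O 3:1, 0.02 M, rt
Reagents that add atoms: water, O
Why: SN1 solvolysis of a benzylic methyl ether whose C4 cation is stabilised by O1 and the 5- and 7-benzyloxy groups; water in large excess and high dilution should give the alcohol (axial attack, hence mainly 2,4-trans), while C2 is untouched because C2–O1 ionisation would need a far less stabilised cation.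

Step 8
Reactants: 15 (2S,4R)-5,7-bis(benzyloxy)-6-[2,3-bis(benzyloxy)benzyl]flavan-4-ol
Product: 16 (2S)-5,7-bis(benzyloxy)-6-[2,3-bis(benzyloxy)benzyl]flavanone
Conditions: Dess–Martin periodinane, NaHCO3, CH2Cl2, 0 °C → rt
Reagents that add atoms: none
Why: Dess–Martin oxidation of a secondary benzylic alcohol to the ketone; the buffered, non-basic medium avoids ring opening to the chalcone, so the 2S centre should be kept and both C4 epimers converge.

Step 9
Reactants: 16 (2S)-5,7-bis(benzyloxy)-6-[2,3-bis(benzyloxy)benzyl]flavanone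
Product: 17 (2S)-6-(2,3-dihydroxybenzyl)-5,7-dihydroxyflavanone (target, CNP0348560.1)
Conditions: H2 (1 atm), 10% Pd/C, EtOAc/MeOH, rt
Reagents that add atoms: none
Why: Catalytic hydrogenolysis of four aryl benzyl ethers under neutral conditions; the cyclic C2–O1 benzylic ether, the diarylmethane and the hydrogen-bonded C4 ketone react much more slowly, so stopping after four equivalents of H2 should give the target with C2 unchanged.

**Compound list**

1 | 3,5-bis(benzyloxy)phenol | Oc1cc(OCc2ccccc2)cc(OCc2ccccc2)c1 | starting material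
2 | [3,5-bis(benzyloxy)phenoxy]triisopropylsilane | CC(C)[Si](Oc1cc(OCc2ccccc2)cc(OCc2ccccc2)c1)(C(C)C)C(C)C | intermediate
3 | 2,3-bis(benzyloxy)benzaldehyde | O=Cc1cccc(OCc2ccccc2)c1OCc1ccccc1 | starting material
4 | [2,6-bis(benzyloxy)-4-(triisopropylsilyloxy)phenyl]lithium | [Li]c1c(OCc2ccccc2)cc(O[Si](C(C)C)(C(C)C)C(C)C)cc1OCc1ccccc1 | intermediate (not isolated)
5 | [2,6-bis(benzyloxy)-4-(triisopropylsilyloxy)phenyl][2,3-bis(benzyloxy)phenyl]methanol, racemic | OC(c1cccc(OCc2ccccc2)c1OCc1ccccc1)c1c(OCc2ccccc2)cc(O[Si](C(C)C)(C(C)C)C(C)C)cc1OCc1ccccc1 | intermediate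
6 | {3,5-bis(benzyloxy)-4-[2,3-bis(benzyloxy)benzyl]phenoxy}triisopropylsilane | C(c1cccc(OCc2ccccc2)c1OCc1ccccc1)c1c(OCc2ccccc2)cc(O[Si](C(C)C)(C(C)C)C(C)C)cc1OCc1ccccc1 | intermediate
7 | 3,5-bis(benzyloxy)-4-[2,3-bis(benzyloxy)benzyl]phenol | Oc1cc(OCc2ccccc2)c(Cc2cccc(OCc3ccccc3)c2OCc2ccccc2)c(OCc2ccccc2)c1 | intermediate
8 | 3,5-bis(benzyloxy)-4-[2,3-bis(benzyloxy)benzyl]-2-(hydroxymethyl)phenol, present as its magnesium phenoxide | OCc1c(O)cc(OCc2ccccc2)c(Cc2cccc(OCc3ccccc3)c2OCc2ccccc2)c1OCc1ccccc1 | intermediate (not isolated)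
9 | 4,6-bis(benzyloxy)-5-[2,3-bis(benzyloxy)benzyl]-2-hydroxybenzaldehyde | O=Cc1c(O)cc(OCc2ccccc2)c(Cc2cccc(OCc3ccccc3)c2OCc2ccccc2)c1OCc1ccccc1 | intermediate (key-step precursor)
10 | styrene | C=Cc1ccccc1 | starting material
11 | trimethyl orthoformate | COC(OC)OC | starting material
12 | 3,5-bis(benzyloxy)-4-[2,3-bis(benzyloxy)benzyl]-2-(dimethoxymethyl)phenol | COC(OC)c1c(O)cc(OCc2ccccc2)c(Cc2cccc(OCc3ccccc3)c2OCc2ccccc2)c1OCc1ccccc1 | intermediate (not isolated)
13 | 3,5-bis(benzyloxy)-4-[2,3-bis(benzyloxy)benzyl]-6-(methoxymethylidene)cyclohexa-2,4-dien-1-one (exocyclic C=C geometry not fixed; reacts as its O-protonated ion pair) | COC=C1C(=O)C=C(OCc2ccccc2)C(Cc2cccc(OCc3ccccc3)c2OCc2ccccc2)=C1OCc1ccccc1 | intermediate (not isolated)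
14 | (2S,4S)-5,7-bis(benzyloxy)-6-[2,3-bis(benzyloxy)benzyl]-4-methoxyflavan (2,4-cis) | CO[C@H]1C[C@@H](c2ccccc2)Oc2cc(OCc3ccccc3)c(Cc3cccc(OCc4ccccc4)c3OCc3ccccc3)c(OCc3ccccc3)c21 | intermediate (key-step product)
15 | (2S,4R)-5,7-bis(benzyloxy)-6-[2,3-bis(benzyloxy)benzyl]flavan-4-ol (2,4-trans) | O[C@@H]1C[C@@H](c2ccccc2)Oc2cc(OCc3ccccc3)c(Cc3cccc(OCc4ccccc4)c3OCc3ccccc3)c(OCc3ccccc3)c21 | intermediate
16 | (2S)-5,7-bis(benzyloxy)-6-[2,3-bis(benzyloxy)benzyl]flavanone | O=C1C[C@@H](c2ccccc2)Oc2cc(OCc3ccccc3)c(Cc3cccc(OCc4ccccc4)c3OCc3ccccc3)c(OCc3ccccc3)c21 | intermediate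
17 | (2S)-6-(2,3-dihydroxybenzyl)-5,7-dihydroxyflavanone | O=C1C[C@@H](c2ccccc2)Oc2cc(O)c(Cc3cccc(O)c3O)c(O)c21 | target

**Step count**

Total steps: 9. Longest linear sequence: 9 steps (1 → 17); compounds 3, 10 and 11 enter as purchased partners.

**Steps most likely to fail**

1. Step 6 (proposed new method). The chiral anion may give poor facial selectivity at C2, or the strongly stabilised cation may be captured by styrene so slowly that acid-induced oligomerisation of styrene takes over. The fallback uses known chemistry, sets out from 9 and returns at 16. Aldehyde 9 is treated with propane-1,3-dithiol and BF3·OEt2 to give 3,5-bis(benzyloxy)-4-[2,3-bis(benzyloxy)benzyl]-2-(1,3-dithian-2-yl)phenol F1. Its O,C-dianion (n-BuLi, 2.2 equiv, THF, −30 °C) opens commercial (S)-styrene oxide at the CH2 terminus (Corey–Seebach alkylation, the benzylic centre is not touched) to give (1R)-2-{2-[2,4-bis(benzyloxy)-3-(2,3-bis(benzyloxy)benzyl)-6-hydroxyphenyl]-1,3-dithian-2-yl}-1-phenylethanol F2. PPh3 and diisopropyl azodicarboxylate then close ring C by intramolecular Mitsunobu etherification with inversion, giving (2S)-5,7-bis(benzyloxy)-6-[2,3-bis(benzyloxy)benzyl]-2-phenylspiro[chromane-4,2'-[1,3]dithiane] F3. MeI and CaCO3 in aqueous MeCN unmask the ketone to give 16, and step 9 follows.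

2. Step 2. n-BuLi may deprotonate a benzylic O–CH2 group, leading to Wittig rearrangement, or may lithiate next to the silyloxy group. The fallback sets out from 1 and returns at 5, and generates the organolithium by halogen–lithium exchange on the other ring. Vilsmeier–Haack formylation of 1 (POCl3, DMF) para to the hydroxyl gives 2,6-bis(benzyloxy)-4-hydroxybenzaldehyde F4 after separation from the ortho isomer. TIPSCl and imidazole convert it into 2,6-bis(benzyloxy)-4-(triisopropylsilyloxy)benzaldehyde F5. 1-Bromo-2,3-bis(benzyloxy)benzene F6 (from commercial 3-bromocatechol, BnBr, K2CO3) is exchanged with n-BuLi at −78 °C to [2,3-bis(benzyloxy)phenyl]lithium F7, which adds to F5 to give carbinol 5.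

3. Step 7. The C4 cation may lose a proton to give the flav-3-ene, or attack C8 of a second molecule (Friedel–Crafts self-condensation), instead of being trapped by water. The fallback sets out from 14 and returns at 16, and oxidises instead of solvolysing. DDQ in CH2Cl2 with pH 7 aqueous buffer abstracts hydride from the C4–H of the electron-rich benzylic methyl ether, and the resulting O-methyl oxocarbenium ion is hydrolysed directly to ketone 16, which also makes step 8 unnecessary. No compound outside the list is made (entry none F0).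

**Further compounds**

F1 | step 6 | 3,5-bis(benzyloxy)-4-[2,3-bis(benzyloxy)benzyl]-2-(1,3-dithian-2-yl)phenol | Oc1cc(OCc2ccccc2)c(Cc2cccc(OCc3ccccc3)c2OCc2ccccc2)c(OCc2ccccc2)c1C1SCCCS1
F2 | step 6 | (1R)-2-{2-[2,4-bis(benzyloxy)-3-(2,3-bis(benzyloxy)benzyl)-6-hydroxyphenyl]-1,3-dithian-2-yl}-1-phenylethanol | O[C@H](CC1(SCCCS1)c1c(O)cc(OCc2ccccc2)c(Cc2cccc(OCc3ccccc3)c2OCc2ccccc2)c1OCc1ccccc1)c1ccccc1
F3 | step 6 | (2S)-5,7-bis(benzyloxy)-6-[2,3-bis(benzyloxy)benzyl]-2-phenylspiro[chromane-4,2'-[1,3]dithiane] | S1CCCSC12C[C@@H](c3ccccc3)Oc3cc(OCc4ccccc4)c(Cc4cccc(OCc5ccccc5)c4OCc4ccccc4)c(OCc4ccccc4)c32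
F4 | step 2 | 2,6-bis(benzyloxy)-4-hydroxybenzaldehyde | O=Cc1c(OCc2ccccc2)cc(O)cc1OCc1ccccc1
F5 | step 2 | 2,6-bis(benzyloxy)-4-(triisopropylsilyloxy)benzaldehyde | O=Cc1c(OCc2ccccc2)cc(O[Si](C(C)C)(C(C)C)C(C)C)cc1OCc1ccccc1
F6 | step 2 | 1-bromo-2,3-bis(benzyloxy)benzene | Brc1cccc(OCc2ccccc2)c1OCc1ccccc1
F7 | step 2 | [2,3-bis(benzyloxy)phenyl]lithium | [Li]c1cccc(OCc2ccccc2)c1OCc1ccccc1
F0 | step 7 | none | none
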